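**Retrosynthetic overview**

Numbering: chroman O1, C2 (Me), C3, C4 (isobutyl), C4a, C5 (OH), C6 (CHO), C7 (OH), C8 (CHO), C8a; ten-membered ring C2, C3, C9, C10, C11 (Me), C12, C13, C14 (bears C17, the CMe2OH carbon), C15, C16, with the Z alkene at C11=C12.
Feature: C4 hangs on C4a between two ortho oxygens, O1 (on C8a) and O5 (on C5); once O1 is tied to C2 as a tertiary ether, O5 can still carry an o-quinone methide at C4, and an allylsilane on C2 can close the pyran ring (O1, C2, C3, C4, C4a, C8a) on it through C3.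
Disconnections, last to first: C6/C8 formyl groups; C11=C12 (ring-closing metathesis) and C10-C11 (B-alkyl Suzuki coupling); C4-isobutyl and C3-C4 (one cascade); O1-C2 (palladium-catalysed branched O-allylation); chain C2 and C12-C17 from (R)-α-terpineol, arene and C4 from 2,4,6-trihydroxybenzaldehyde.
Ring order: the benzene ring is bought, the pyran ring closes in the cascade, the ten-membered ring closes last.

Key step: step 10

Assumption: the (R,R) ligand in step 7 is taken to give the (R) ether at C2 from the E carbonate; if a trial shows the opposite sense, the (S,S) ligand is used and nothing else changes.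

TBS = tert-butyldimethylsilyl, MOM = methoxymethyl. Ring-fused compounds 25 to 28 are named with the numbering above.

**Route**

Step 1
Reactants: 1 2,4,6-trihydroxybenzaldehyde
Product: 2 2,6-dihydroxy-4-(methoxymethoxy)benzaldehyde
Conditions: MOMCl (1.0 equiv), iPr2NEt, THF, 0 °C
Reagents that add atoms: chloromethyl methyl ether, COCCl
Why: Williamson-type O-alkylation in which the 4-OH, the most acidic hydroxyl and the only one not hydrogen-bonded to the formyl group, should react first.

Step 2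
Reactants: 3 (R)-α-terpineol
Product: 4 (R)-tert-butyldimethyl{[2-(4-methylcyclohex-3-en-1-yl)propan-2-yl]oxy}silane
Conditions: TBSOTf, 2,6-lutidine, CH2Cl2, 0 °C to rt
Reagents that add atoms: tert-butyldimethylsilyl triflate, CC(C)(C)[Si](C)(C)OS(=O)(=O)C(F)(F)F
Why: silylation of the tertiary alcohol with the silyl triflate; the future C14 centre comes from the chiral pool and is not touched, and the TBS ether is chosen to survive the later mild acid and Vilsmeier steps.

Step 3
Reactants: 4 (R)-α-terpineol TBS ether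
Product: 6 (5R)-5-[2-(TBSO)propan-2-yl]-7,7-dimethoxyheptan-2-one, via keto aldehyde 5 (not isolated)
Conditions: O3, CH2Cl2/MeOH, −78 °C; Me2S, to rt; then CeCl3·7H2O (cat.), HC(OMe)3, MeOH, rt
Reagents that add atoms: ozone, [O-][O+]=O; trimethyl orthoformate, COC(OC)OC
Why: ozonolysis by the Criegee mechanism cleaves the only alkene to the methyl ketone (future C2) and the aldehyde (future C12), and cerium chloride-catalysed acetalisation is selective for the aldehyde over the ketone.

Step 4
Reactants: 6 (5R)-5-[2-(TBSO)propan-2-yl]-7,7-dimethoxyheptan-2-one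
Product: 7 ethyl (2E,6R)-6-[2-(TBSO)propan-2-yl]-8,8-dimethoxy-3-methyloct-2-enoate
Conditions: (EtO)2P(O)CH2CO2Et, NaH, THF, 0 to 50 °C; E ester separated from the minor Z ester by chromatography
Reagents that add atoms: triethyl phosphonoacetate, CCOC(=O)CP(=O)(OCC)OCC
Why: Horner-Wadsworth-Emmons olefination of the methyl ketone should favour the E enoate with the chain trans to the ester; only the E isomer is carried on because the alkene geometry decides the sense of step 7.

Step 5
Reactants: 7 ethyl (2E,6R)-6-[2-(TBSO)propan-2-yl]-8,8-dimethoxy-3-methyloct-2-enoate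
Product: 8 (2E,6R)-6-[2-(TBSO)propan-2-yl]-8,8-dimethoxy-3-methyloct-2-en-1-ol
Conditions: iBu2AlH (2.5 equiv), CH2Cl2, −78 °C; aq. KNaC4H4O6
Reagents that add atoms: none
Why: 1,2-reduction of the enoate by the aluminium hydride gives the allylic alcohol with the E geometry retained, the acetal and silyl ether being inert.

Step 6
Reactants: 8 (2E,6R)-6-[2-(TBSO)propan-2-yl]-8,8-dimethoxy-3-methyloct-2-en-1-ol
Product: 9 (2E,6R)-6-[2-(TBSO)propan-2-yl]-8,8-dimethoxy-3-methyloct-2-en-1-yl methyl carbonate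
Conditions: ClCO2Me, pyridine, CH2Cl2, 0 °C
Reagents that add atoms: methyl chloroformate, COC(=O)Cl
Why: acylation of the primary allylic alcohol gives the carbonate, which ionises readily with zerovalent palladium and releases methoxide as the internal base.

Step 7
Reactants: 9 (2E,6R)-6-[2-(TBSO)propan-2-yl]-8,8-dimethoxy-3-methyloct-2-en-1-yl methyl carbonate; 2 2,6-dihydroxy-4-(methoxymethoxy)benzaldehyde
Product: 10 2-{[(3R,6R)-6-[2-(TBSO)propan-2-yl]-8,8-dimethoxy-3-methyloct-1-en-3-yl]oxy}-6-hydroxy-4-(methoxymethoxy)benzaldehyde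
Conditions: Pd2(dba)3·CHCl3 (2 mol%), (R,R)-DACH-phenyl ligand N,N'-[(1R,2R)-cyclohexane-1,2-diyl]bis[2-(diphenylphosphanyl)benzamide] (6 mol%), 2 (1.8 equiv), CH2Cl2, rt
Reagents that add atoms: none
Why: Tsuji-Trost asymmetric allylic etherification in which the phenoxide attacks the more substituted terminus of the π-allylpalladium complex, as known for phenols with trisubstituted allylic carbonates and this ligand class; the chiral ligand sets C2 as R, and the excess of the symmetric diphenol should limit double allylation.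

Step 8
Reactants: 10 branched vinyl ether from step 7; 11 allyltrimethylsilane
Product: 12 2-{[(2E,4R,7R)-7-[2-(TBSO)propan-2-yl]-9,9-dimethoxy-4-methyl-1-(trimethylsilyl)non-2-en-4-yl]oxy}-6-hydroxy-4-(methoxymethoxy)benzaldehyde
Conditions: second-generation Hoveyda-Grubbs catalyst (10 mol%), 11 (8 equiv), CH2Cl2, 40 °C
Reagents that add atoms: none
Why: olefin cross-metathesis between the hindered vinyl group, which cannot homodimerise, and an excess of the reactive allylsilane; the fully substituted neighbour should favour the E allylsilane.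

Step 9
Reactants: 12 E allylsilane phenol from step 8
Product: 13 tert-butyl 2-formyl-3-{[(2E,4R,7R)-7-[2-(TBSO)propan-2-yl]-9,9-dimethoxy-4-methyl-1-(trimethylsilyl)non-2-en-4-yl]oxy}-5-(methoxymethoxy)phenyl carbonate
Conditions: Boc2O, iPr2NEt, DMAP (cat.), THF, 0 °C to rt
Reagents that add atoms: di-tert-butyl dicarbonate, CC(C)(C)OC(=O)OC(=O)OC(C)(C)C
Why: DMAP-catalysed O-acylation of the remaining phenol installs the aryl tert-butyl carbonate on O5, the group that migrates in the next step.

Step 10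
Reactants: 13 O-Boc salicylaldehyde with the tertiary allylsilane ether at O1; 14 isobutylmagnesium bromide
Product: 18 (2R,3S,4S)-2-[(3R)-3-[2-(TBSO)propan-2-yl]-5,5-dimethoxypentyl]-3-ethenyl-7-(methoxymethoxy)-2-methyl-4-(2-methylpropyl)-3,4-dihydro-2H-chromen-5-ol, via bromomagnesium alkoxide 15 (not isolated), via carbonate-shifted phenoxide 16 (not isolated), via o-quinone methide 17 (not isolated)
Conditions: 14 (1.05 equiv, Et2O), toluene/Et2O, 0.01 M, −78 °C; then to 0 °C; aq. NH4Cl
Reagents that add atoms: none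
Why: Proposed new method: the Grignard reagent adds to the aldehyde, the alkoxide 15 takes the Boc group from O5 (16) and loss of tert-butyl carbonate unmasks the magnesium-bound o-quinone methide 17 without acid, which the tethered E allylsilane attacks at C4 through C3 with anti loss of silicon; the closest known reactions are the Grignard-triggered generation of o-quinone methides from O-Boc salicylaldehydes, so far trapped by a second organometallic or an enol ether, and Hosomi-Sakurai additions of allylsilanes to quinone methides and benzylic cations. The pyran ring closes as a six-membered chair, endo to the C4=C4a bond and exo to the allylsilane, and rearomatisation with transfer of Me3Si to tert-butoxide makes it irreversible. C4 is set by the methide geometry, with isobutyl on the C5 side away from the bulky O1 ether so that it becomes equatorial. C3 is set by the chair, in which the C3=C9 bond is equatorial and anti to C4=C4a (3,4-trans) and the C16 chain on the preset C2 centre is equatorial with methyl axial (2,3-trans), O1 being alkylated so that C2 is never ionised. The step needs the aldehyde to react before the carbonate and the closure to outrun a second Grignard addition or tautomerisation of the methide, which 1.05 equiv at −78 °C, high dilution and the short tether should secure. It also needs the (2R,3S,4S) isomer: the 3,4 relation is secured by the chair, while the 2,3 relation rests only on the modest preference of the chain over methyl for the equatorial site and is the weak point of the step.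

Step 11
Reactants: 18 3-vinylchroman-5-ol from step 10
Product: 19 (2R,3S,4S)-2-[(3R)-3-[2-(TBSO)propan-2-yl]-5,5-dimethoxypentyl]-3-ethenyl-5,7-bis(methoxymethoxy)-2-methyl-4-(2-methylpropyl)chroman
Conditions: NaH, MOMCl, THF/DMF, 0 °C
Reagents that add atoms: chloromethyl methyl ether, COCCl
Why: Williamson-type alkylation of the sodium phenoxide masks O5 for the borane, ylide and metathesis steps.

Step 12
Reactants: 19 bis-MOM 3-vinylchroman; 20 2-bromopropene
Product: 22 (2R,3S,4S)-2-[(3R)-3-[2-(TBSO)propan-2-yl]-5,5-dimethoxypentyl]-5,7-bis(methoxymethoxy)-2-methyl-3-(3-methylbut-3-en-1-yl)-4-(2-methylpropyl)chroman, via B-alkyl-9-BBN adduct 21 (not isolated)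
Conditions: 9-BBN (9-borabicyclo[3.3.1]nonane), THF, 0 °C to rt; then 20 (5 equiv), Pd(dppf)Cl2·CH2Cl2 (5 mol%), aq. K3PO4, DMF, 50 °C, sealed
Reagents that add atoms: none
Why: anti-Markovnikov hydroboration of the only alkene followed by B-alkyl Suzuki-Miyaura coupling with the vinyl bromide forms C10-C11 without touching a stereocentre.

Step 13
Reactants: 22 isopropenyl acetal from step 12
Product: 23 (3R)-3-[2-(TBSO)propan-2-yl]-5-[(2R,3S,4S)-5,7-bis(methoxymethoxy)-2-methyl-3-(3-methylbut-3-en-1-yl)-4-(2-methylpropyl)chroman-2-yl]pentanal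
Conditions: PPTS (cat.), acetone/H2O, 40 °C
Reagents that add atoms: water, O
Why: acid-catalysed hydrolysis of the dimethyl acetal under conditions mild enough that the aryl MOM ethers, the tertiary TBS ether and the 1,1-disubstituted alkene should persist.

Step 14
Reactants: 23 aldehyde from step 13
Product: 24 (2R,3S,4S)-2-[(3R)-3-[2-(TBSO)propan-2-yl]hex-5-en-1-yl]-5,7-bis(methoxymethoxy)-2-methyl-3-(3-methylbut-3-en-1-yl)-4-(2-methylpropyl)chroman
Conditions: Ph3PCH3Br, KOtBu, THF, 0 °C to rt
Reagents that add atoms: methyltriphenylphosphonium bromide, C[P+](c1ccccc1)(c1ccccc1)c1ccccc1.[Br-]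
Why: Wittig methylenation of the aldehyde; C14 is β to the carbonyl and cannot epimerise.

Step 15
Reactants: 24 diene from step 14
Product: 25 (2R,3S,4S,14R,11Z)-4-isobutyl-5,7-bis(methoxymethoxy)-2,11-dimethyl-14-[2-(TBSO)propan-2-yl] chroman fused at C2/C3 to the C9-C16 cyclodecene
Conditions: second-generation Grubbs catalyst (10 mol%), toluene, 0.001 M, 80 °C
Reagents that add atoms: none
Why: ring-closing metathesis between the monosubstituted and the 1,1-disubstituted alkene forms C11=C12 with loss of ethene; the trans-diequatorial arms on C2 and C3 preorganise the closure, and the ten-membered ring should take the trisubstituted alkene as the less strained Z isomer.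

Step 16
Reactants: 25 bis-MOM cyclodecene-fused chroman
Product: 26 (2R,3S,4S,14R,11Z)-4-isobutyl-2,11-dimethyl-14-[2-(TBSO)propan-2-yl] cyclodecene-fused chroman-5,7-diol
Conditions: ZnBr2, n-PrSH, CH2Cl2, 0 °C
Reagents that add atoms: none
Why: Lewis acid-assisted cleavage of both aryl MOM ethers with the thiol as trap for the methoxymethyl cation, which keeps the electron-rich ring from being alkylated, while the TBS ether keeps O17 from adding across C11=C12.

Step 17
Reactants: 26 5,7-diphenol from step 16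
Product: 27 (2R,3S,4S,14R,11Z)-5,7-dihydroxy-4-isobutyl-2,11-dimethyl-14-[2-(TBSO)propan-2-yl] cyclodecene-fused chroman-6,8-dicarbaldehyde
Conditions: POCl3 (6 equiv), DMF, 0 to 40 °C; then aq. NaOAc, 50 °C
Reagents that add atoms: N,N-dimethylformamide, CN(C)C=O; water, O
Why: twofold Vilsmeier-Haack formylation at C6 and C8, the only free positions of the phloroglucinol-type ring, as known for phloroglucinol itself; hydrolysis of the iminium groups gives the hydrogen-bonded dialdehyde.

Step 18
Reactants: 27 TBS-protected dialdehyde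
Product: 28 CNP0570248.1, (2R,3S,4S,14R,11Z)-5,7-dihydroxy-14-(2-hydroxypropan-2-yl)-4-isobutyl-2,11-dimethyl cyclodecene-fused chroman-6,8-dicarbaldehyde
Conditions: Bu4NF (excess), THF, 60 °C; aq. NH4Cl
Reagents that add atoms: none
Why: fluoride cleavage of the tertiary TBS ether under non-acidic conditions, so that the free C17 hydroxyl never meets acid in the presence of the C11=C12 alkene.

**Compound list**

1 | 2,4,6-trihydroxybenzaldehyde | O=Cc1c(O)cc(O)cc1O | starting material
2 | 2,6-dihydroxy-4-(methoxymethoxy)benzaldehyde | O=Cc1c(O)cc(OCOC)cc1O | intermediate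
3 | (R)-α-terpineol | CC1=CC[C@@H](CC1)C(C)(C)O | starting material
4 | (R)-α-terpineol TBS ether | CC1=CC[C@@H](CC1)C(C)(C)O[Si](C)(C)C(C)(C)C | intermediate
5 | (3R)-3-[2-(TBSO)propan-2-yl]-6-oxoheptanal | O=CC[C@H](C(C)(C)O[Si](C)(C)C(C)(C)C)CCC(C)=O | intermediate (not isolated)
6 | (5R)-5-[2-(TBSO)propan-2-yl]-7,7-dimethoxyheptan-2-one | COC(OC)C[C@H](C(C)(C)O[Si](C)(C)C(C)(C)C)CCC(C)=O | intermediate
7 | ethyl (2E,6R)-6-[2-(TBSO)propan-2-yl]-8,8-dimethoxy-3-methyloct-2-enoate | COC(OC)C[C@H](C(C)(C)O[Si](C)(C)C(C)(C)C)CC/C(C)=C/C(=O)OCC | intermediate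
8 | (2E,6R)-6-[2-(TBSO)propan-2-yl]-8,8-dimethoxy-3-methyloct-2-en-1-ol | COC(OC)C[C@H](C(C)(C)O[Si](C)(C)C(C)(C)C)CC/C(C)=C/CO | intermediate
9 | methyl carbonate of 8 | COC(OC)C[C@H](C(C)(C)O[Si](C)(C)C(C)(C)C)CC/C(C)=C/COC(=O)OC | intermediate
10 | 2-{[(3R,6R)-6-[2-(TBSO)propan-2-yl]-8,8-dimethoxy-3-methyloct-1-en-3-yl]oxy}-6-hydroxy-4-(methoxymethoxy)benzaldehyde | COC(OC)C[C@H](C(C)(C)O[Si](C)(C)C(C)(C)C)CC[C@@](C=C)(C)Oc1cc(OCOC)cc(O)c1C=O | intermediate
11 | allyltrimethylsilane | C=CC[Si](C)(C)C | starting material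
12 | 2-{[(2E,4R,7R)-7-[2-(TBSO)propan-2-yl]-9,9-dimethoxy-4-methyl-1-(trimethylsilyl)non-2-en-4-yl]oxy}-6-hydroxy-4-(methoxymethoxy)benzaldehyde | COC(OC)C[C@H](C(C)(C)O[Si](C)(C)C(C)(C)C)CC[C@@](/C=C/C[Si](C)(C)C)(C)Oc1cc(OCOC)cc(O)c1C=O | intermediate
13 | tert-butyl carbonate of 12 at the phenol (O5), key-step precursor | COC(OC)C[C@H](C(C)(C)O[Si](C)(C)C(C)(C)C)CC[C@@](/C=C/C[Si](C)(C)C)(C)Oc1cc(OCOC)cc(OC(=O)OC(C)(C)C)c1C=O | intermediate
14 | isobutylmagnesium bromide | CC(C)C[Mg]Br | starting material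
15 | bromomagnesium alkoxide from addition of 14 to the formyl group of 13 (both benzylic epimers) | COC(OC)C[C@H](C(C)(C)O[Si](C)(C)C(C)(C)C)CC[C@@](/C=C/C[Si](C)(C)C)(C)Oc1cc(OCOC)cc(OC(=O)OC(C)(C)C)c1C(CC(C)C)O[Mg]Br | intermediate (not isolated)
16 | bromomagnesium phenoxide at O5 with the tert-butyl carbonate on the benzylic oxygen | COC(OC)C[C@H](C(C)(C)O[Si](C)(C)C(C)(C)C)CC[C@@](/C=C/C[Si](C)(C)C)(C)Oc1cc(OCOC)cc(O[Mg]Br)c1C(CC(C)C)OC(=O)OC(C)(C)C | intermediate (not isolated)
17 | (6Z)-5-{[allylsilane chain of 12]oxy}-3-(methoxymethoxy)-6-(3-methylbutylidene)cyclohexa-2,4-dien-1-one, the o-quinone methide | COC(OC)C[C@H](C(C)(C)O[Si](C)(C)C(C)(C)C)CC[C@@](/C=C/C[Si](C)(C)C)(C)OC1=CC(OCOC)=CC(=O)/C1=C\CC(C)C | intermediate (not isolated)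
18 | (2R,3S,4S)-2-[(3R)-3-[2-(TBSO)propan-2-yl]-5,5-dimethoxypentyl]-3-ethenyl-7-(methoxymethoxy)-2-methyl-4-(2-methylpropyl)-3,4-dihydro-2H-chromen-5-ol, key-step product | COC(OC)C[C@H](C(C)(C)O[Si](C)(C)C(C)(C)C)CC[C@@]1(C)Oc2cc(OCOC)cc(O)c2[C@@H](CC(C)C)[C@@H]1C=C | intermediate
19 | 5-O-MOM ether of 18 | COC(OC)C[C@H](C(C)(C)O[Si](C)(C)C(C)(C)C)CC[C@@]1(C)Oc2cc(OCOC)cc(OCOC)c2[C@@H](CC(C)C)[C@@H]1C=C | intermediate
20 | 2-bromopropene | C=C(C)Br | starting material
21 | B-alkyl-9-BBN adduct of 19 (boron on C10) | COC(OC)C[C@H](C(C)(C)O[Si](C)(C)C(C)(C)C)CC[C@@]1(C)Oc2cc(OCOC)cc(OCOC)c2[C@@H](CC(C)C)[C@@H]1CCB1C2CCCC1CCC2 | intermediate (not isolated)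
22 | (2R,3S,4S)-2-[(3R)-3-[2-(TBSO)propan-2-yl]-5,5-dimethoxypentyl]-5,7-bis(methoxymethoxy)-2-methyl-3-(3-methylbut-3-en-1-yl)-4-(2-methylpropyl)chroman | COC(OC)C[C@H](C(C)(C)O[Si](C)(C)C(C)(C)C)CC[C@@]1(C)Oc2cc(OCOC)cc(OCOC)c2[C@@H](CC(C)C)[C@@H]1CCC(C)=C | intermediate
23 | (3R)-3-[2-(TBSO)propan-2-yl]-5-[(2R,3S,4S)-5,7-bis(methoxymethoxy)-2-methyl-3-(3-methylbut-3-en-1-yl)-4-(2-methylpropyl)chroman-2-yl]pentanal | O=CC[C@H](C(C)(C)O[Si](C)(C)C(C)(C)C)CC[C@@]1(C)Oc2cc(OCOC)cc(OCOC)c2[C@@H](CC(C)C)[C@@H]1CCC(C)=C | intermediate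
24 | (2R,3S,4S)-2-[(3R)-3-[2-(TBSO)propan-2-yl]hex-5-en-1-yl]-5,7-bis(methoxymethoxy)-2-methyl-3-(3-methylbut-3-en-1-yl)-4-(2-methylpropyl)chroman | C=CC[C@H](C(C)(C)O[Si](C)(C)C(C)(C)C)CC[C@@]1(C)Oc2cc(OCOC)cc(OCOC)c2[C@@H](CC(C)C)[C@@H]1CCC(C)=C | intermediate
25 | (2R,3S,4S,14R,11Z) cyclodecene-fused chroman, 5,7-bis(MOM) ether, 17-O-TBS ether | C/C1=C/C[C@H](C(C)(C)O[Si](C)(C)C(C)(C)C)CC[C@@]2(C)Oc3cc(OCOC)cc(OCOC)c3[C@@H](CC(C)C)[C@@H]2CC1 | intermediate
26 | (2R,3S,4S,14R,11Z) cyclodecene-fused chroman-5,7-diol, 17-O-TBS ether | C/C1=C/C[C@H](C(C)(C)O[Si](C)(C)C(C)(C)C)CC[C@@]2(C)Oc3cc(O)cc(O)c3[C@@H](CC(C)C)[C@@H]2CC1 | intermediate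
27 | (2R,3S,4S,14R,11Z) 5,7-dihydroxy-6,8-dicarbaldehyde, 17-O-TBS ether | C/C1=C/C[C@H](C(C)(C)O[Si](C)(C)C(C)(C)C)CC[C@@]2(C)Oc3c(C=O)c(O)c(C=O)c(O)c3[C@@H](CC(C)C)[C@@H]2CC1 | intermediate
28 | CNP0570248.1, (2R,3S,4S,14R,11Z) | C/C1=C/C[C@H](C(C)(C)O)CC[C@@]2(C)Oc3c(C=O)c(O)c(C=O)c(O)c3[C@@H](CC(C)C)[C@@H]2CC1 | target

**Step count**

Total steps: 18. Longest linear sequence: 17 (steps 2 to 18, from (R)-α-terpineol); step 1 is a one-step branch.

**Steps most likely to fail**

Step 10 (key step). The methide may be used up by a second molecule of the Grignard reagent or by tautomerisation to the styrene before the allylsilane closes, and the C2 centre may discriminate poorly between the two faces of C3 because methyl and the chain differ little at the carbon bound to C2. Fallback by known chemistry, setting out from 12 and returning at 19: the phenol of 12 is alkylated with MOMCl and NaH to the bis-MOM aldehyde F1, which has no migrating group. Isobutylmagnesium bromide (THF, −78 °C) then adds to give the benzylic alcohol F2 as a mixture of epimers. Catalytic Sc(OTf)3 in CH2Cl2 at −40 °C ionises this doubly ortho- and para-oxygenated benzylic alcohol, and the allylsilane closes the pyran ring in an intramolecular Hosomi-Sakurai substitution to give 19 directly. In either version the C2,C3 isomers are diastereomers and would be separated at 18 or 19.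

Step 15. Intermolecular metathesis of the monosubstituted alkene (oligomers), slow engagement of the 1,1-disubstituted alkene, or closure to the E alkene may compete. Fallback, setting out from 19 and returning at 25: PPTS in acetone/H2O should unmask the aldehyde with the C3 vinyl group intact F3. Stork-Zhao olefination with Ph3P=C(I)CH3 (from [Ph3PCH(I)CH3]I and NaN(SiMe3)2, THF, −78 °C) should give the (Z)-2-iodoalkene with iodine cis to C13 F4. 9-BBN then hydroborates only the vinyl group to the B-alkyl borane F5. Slow addition of F5 to Pd(dppf)Cl2·CH2Cl2, AsPh3 and Cs2CO3 in DMF/THF/H2O at high dilution closes C10-C11 by intramolecular B-alkyl Suzuki-Miyaura coupling with retention at C11, giving 25 with the Z geometry fixed beforehand. Steps 12 to 15 and 2-bromopropene are then not needed.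

Step 17. The second formylation may stall once the first iminium group has deactivated the ring, and the hydrogen chloride set free may attack the C11=C12 alkene. Fallback, setting out from 25 (both MOM ethers in place) and returning at 27: n-BuLi and TMEDA in THF at 0 °C, then DMF, should give the 6-carbaldehyde F6 by directed ortho-metalation between the two MOM ethers. LiN(Me)CH2CH2NMe2 then masks this aldehyde in the flask as its α-amino alkoxide, n-BuLi metalates C8 between O1 and the C7 MOM ether, and DMF gives the 6,8-dicarbaldehyde bis-MOM ether F7. 2 M HCl in THF/MeOH at rt removes the two MOM ethers, now ortho to formyl groups on a deactivated ring and with O17 still silylated, and gives 27.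

**Further compounds**

F1 | step 10 | 2-{[(2E,4R,7R)-7-[2-(TBSO)propan-2-yl]-9,9-dimethoxy-4-methyl-1-(trimethylsilyl)non-2-en-4-yl]oxy}-4,6-bis(methoxymethoxy)benzaldehyde | COC(OC)C[C@H](C(C)(C)O[Si](C)(C)C(C)(C)C)CC[C@@](/C=C/C[Si](C)(C)C)(C)Oc1cc(OCOC)cc(OCOC)c1C=O
F2 | step 10 | 1-[2-(allylsilane ether of F1)-4,6-bis(methoxymethoxy)phenyl]-3-methylbutan-1-ol, both carbinol epimers | COC(OC)C[C@H](C(C)(C)O[Si](C)(C)C(C)(C)C)CC[C@@](/C=C/C[Si](C)(C)C)(C)Oc1cc(OCOC)cc(OCOC)c1C(O)CC(C)C
F3 | step 15 | (3R)-3-[2-(TBSO)propan-2-yl]-5-[(2R,3S,4S)-3-ethenyl-5,7-bis(methoxymethoxy)-2-methyl-4-(2-methylpropyl)chroman-2-yl]pentanal | O=CC[C@H](C(C)(C)O[Si](C)(C)C(C)(C)C)CC[C@@]1(C)Oc2cc(OCOC)cc(OCOC)c2[C@@H](CC(C)C)[C@@H]1C=C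
F4 | step 15 | (Z)-2-iodoalkene from F3, (2R,3S,4S)-3-ethenyl-2-[(3R,5Z)-6-iodo-3-[2-(TBSO)propan-2-yl]hept-5-en-1-yl]-5,7-bis(methoxymethoxy)-2-methyl-4-(2-methylpropyl)chroman | C/C(I)=C/C[C@H](C(C)(C)O[Si](C)(C)C(C)(C)C)CC[C@@]1(C)Oc2cc(OCOC)cc(OCOC)c2[C@@H](CC(C)C)[C@@H]1C=C
F5 | step 15 | B-alkyl-9-BBN adduct of F4 (boron on C10) | C/C(I)=C/C[C@H](C(C)(C)O[Si](C)(C)C(C)(C)C)CC[C@@]1(C)Oc2cc(OCOC)cc(OCOC)c2[C@@H](CC(C)C)[C@@H]1CCB1C2CCCC1CCC2
F6 | step 17 | 6-carbaldehyde of 25 | C/C1=C/C[C@H](C(C)(C)O[Si](C)(C)C(C)(C)C)CC[C@@]2(C)Oc3cc(OCOC)c(C=O)c(OCOC)c3[C@@H](CC(C)C)[C@@H]2CC1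
F7 | step 17 | 6,8-dicarbaldehyde of 25 | C/C1=C/C[C@H](C(C)(C)O[Si](C)(C)C(C)(C)C)CC[C@@]2(C)Oc3c(C=O)c(OCOC)c(C=O)c(OCOC)c3[C@@H](CC(C)C)[C@@H]2CC1
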